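The carbocycle of the isochromenedione (C4a, C5, C6, C7, C8, C8a) carries a 1,3-dicarbonyl unit C6–C7–C8 around the quaternary carbinol C7, with C6 bonded to C5 and C8 to C8a. Cutting C5–C6 and C8–C8a leaves an enantiopure 2-methyl-2-oxymalonyl unit and a 4-methylene-4H-pyran in which C5 is the exocyclic carbon and C8a a ring β-carbon. The key step joins both in one flask: the acid chloride end of a malonyl half-ester chloride acylates the exocyclic carbon, the ester end then acylates C8a, and the ring closes with C7 already in place. The pyran partner is a 2-(3-silyloxypropenyl)-4-methylpyrylium salt, deprotonated in situ to the methylenepyran.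

Key step: step 10

Assumption: the esterase of step 8 is taken to hydrolyse the ester group whose loss gives the (R)-half-ester 12; the opposite outcome is covered by the fallback for step 8.
Remark: the descriptors (R)-12, (S)-13, (R)-15 and (R)-16 denote one unchanged spatial arrangement at the quaternary carbon; they alternate only because CIP priorities change.
Remark: no error was found in the target structure (C7 is R). The pyranone is built from maltol, whose extra ring oxygen is removed in steps 1 and 2, so that the pyran carbon that becomes C8a carries only hydrogen.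

Step 1
Reactants: 1 maltol (3-hydroxy-2-methyl-4H-pyran-4-one)
Product: 2 2-methyl-4-oxo-4H-pyran-3-yl trifluoromethanesulfonate
Conditions: Tf2O, pyridine, CH2Cl2, 0 °C
Reagents that add atoms: trifluoromethanesulfonic anhydride, O=S(=O)(OS(=O)(=O)C(F)(F)F)C(F)(F)F
Why: O-sulfonylation of the acidic enolic hydroxyl turns the superfluous ring oxygen into a leaving group for reductive removal.

Step 2
Reactants: 2 2-methyl-4-oxo-4H-pyran-3-yl trifluoromethanesulfonate
Product: 3 2-methyl-4H-pyran-4-one
Conditions: Pd(OAc)2 (cat.), 1,3-bis(diphenylphosphino)propane, HCO2H, Et3N, DMF, 60 °C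
Reagents that add atoms: none
Why: Palladium-catalysed formate reduction of an enol triflate (oxidative addition to zerovalent palladium, formate exchange, loss of CO2, reductive elimination of C–H); the vinylogous ester carbonyl is inert.

Step 3
Reactants: 3 2-methyl-4H-pyran-4-one; 4 (tert-butyldimethylsilyloxy)acetaldehyde
Product: 5 (±)-2-[3-(tert-butyldimethylsilyloxy)-2-hydroxypropyl]-4H-pyran-4-one
Conditions: LiN(SiMe3)2, THF, −78 °C; then 4, −78 °C
Reagents that add atoms: none
Why: Vinylogous aldol addition: the 2-methyl group is the most acidic C–H (its anion is the extended dienolate) and adds through the exocyclic carbon to the aldehyde; the new carbinol centre is racemic and is removed in step 4.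

Step 4
Reactants: 5 (±)-2-[3-(tert-butyldimethylsilyloxy)-2-hydroxypropyl]-4H-pyran-4-one
Product: 6 2-[(E)-3-(tert-butyldimethylsilyloxy)prop-1-enyl]-4H-pyran-4-one
Conditions: MsCl, Et3N, CH2Cl2, 0 °C; then DBU, rt
Reagents that add atoms: none
Why: Mesylation and E1cB elimination through the vinylogous enolate; conjugation with the pyranone makes the (E)-alkene the thermodynamic product.

Step 5
Reactants: 6 2-[(E)-3-(tert-butyldimethylsilyloxy)prop-1-enyl]-4H-pyran-4-one
Product: 8 2-[(E)-3-(tert-butyldimethylsilyloxy)prop-1-enyl]-4-methylpyrylium tetrafluoroborate, via pyranol 7 (not isolated)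
Conditions: MeLi, THF, −78 °C; H2O; crude in Et2O, HBF4·OEt2 (1.0 equiv), −78 °C, filtration
Reagents that add atoms: methyllithium, [Li]C; tetrafluoroboric acid (diethyl ether complex), [H+].F[B-](F)(F)F
Why: 1,2-Addition of the hard organolithium to the pyranone carbonyl, then acid ionisation of the tertiary bis-vinylogous carbinol to the aromatic cation (the classical pyrylium synthesis from 4-pyranones); the single equivalent of acid is consumed at once by the carbinol and the salt precipitates, which should spare the silyl ether.

Step 6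
Reactants: 9 dimethyl methylmalonate
Product: 10 dimethyl 2-hydroxy-2-methylmalonate
Conditions: NaH, THF, 0 °C; then 2-(phenylsulfonyl)-3-phenyloxaziridine, −78 → 0 °C
Reagents that add atoms: 2-(phenylsulfonyl)-3-phenyloxaziridine, O=S(=O)(c1ccccc1)N1OC1c1ccccc1
Why: Enolate hydroxylation by electrophilic oxygen transfer from an N-sulfonyloxaziridine; the product is achiral.

Step 7
Reactants: 10 dimethyl 2-hydroxy-2-methylmalonate
Product: 11 dimethyl 2-(methoxymethoxy)-2-methylmalonate
Conditions: MOMCl, i-Pr2NEt, Bu4NI (cat.), CH2Cl2, 40 °C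
Reagents that add atoms: chloromethyl methyl ether, COCCl
Why: O-Alkylation of the tertiary alcohol by the highly reactive α-chloro ether (acetal formation); the small acetal keeps the prochiral centre compact for the enzyme and cannot be acylated later.

Step 8
Reactants: 11 dimethyl 2-(methoxymethoxy)-2-methylmalonate
Product: 12 (R)-3-methoxy-2-(methoxymethoxy)-2-methyl-3-oxopropanoic acid
Conditions: pig liver esterase, phosphate buffer pH 7.5/DMSO, 25 °C, pH-stat (1 M NaOH); then HCl to pH 2
Reagents that add atoms: water, O
Why: Enzymatic desymmetrisation of a prochiral 2,2-disubstituted malonate: the esterase hydrolyses one of the two enantiotopic methyl esters and stops at the mono-acid, and this choice in the active site sets the stereocentre that becomes C7.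

Step 9
Reactants: 12 (R)-3-methoxy-2-(methoxymethoxy)-2-methyl-3-oxopropanoic acid
Product: 13 methyl (S)-3-chloro-2-(methoxymethoxy)-2-methyl-3-oxopropanoate
Conditions: 1-chloro-N,N,2-trimethylprop-1-en-1-amine, CH2Cl2, 0 °C, used at once as a solution
Reagents that add atoms: 1-chloro-N,N,2-trimethylprop-1-en-1-amine, CC(C)=C(Cl)N(C)C
Why: Acid chloride formation with an α-chloroenamine under neutral conditions, so that no HCl attacks the acetal; the quaternary centre has no α-hydrogen and cannot racemise.

Step 10
Reactants: 8 2-[(E)-3-(tert-butyldimethylsilyloxy)prop-1-enyl]-4-methylpyrylium tetrafluoroborate; 13 methyl (S)-3-chloro-2-(methoxymethoxy)-2-methyl-3-oxopropanoate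
Product: 16 (R)-3-[(E)-3-(tert-butyldimethylsilyloxy)prop-1-enyl]-7-(methoxymethoxy)-7-methyl-6H-isochromene-6,8(7H)-dione, via methylenepyran 14 (not isolated), via ylidene ketone 15 (not isolated)
Conditions: i-Pr2NEt, CH2Cl2, −78 °C; then 13, −78 → 0 °C; then MgBr2·OEt2, i-Pr2NEt, 0 °C → rt
Reagents that add atoms: none
Why: Proposed new method: i-Pr2NEt removes a proton from the 4-methyl group of 8 (the cross-conjugated 4-methylene anhydrobase is the preferred one and deprotonation at the side-chain CH2 is reversible), and the exocyclic carbon of trienol ether 14, which has the largest HOMO coefficient and regains pyrylium aromaticity on attack, adds to the acid chloride of 13, loss of HCl giving the push-pull ylidene ketone 15 (C5–C6). MgBr2 then binds the C6 carbonyl and raises the pyrylium character of the ring, bromide adds reversibly at the unsubstituted C1, and the magnesium dienolate so formed attacks through its γ-carbon C8a the methyl ester, itself activated by chelation with the C7 ether oxygen, after which loss of methoxide and amine-assisted loss of HBr restore the pyran (C8–C8a). The closest known reaction types are the C-acylation of 4-methylenepyran anhydrobases at the exocyclic carbon by acid chlorides and the Lewis acid–halide variants of the Morita–Baylis–Hillman reaction, in which a relay nucleophile adds to the β-carbon of an enone and the resulting enolate attacks a carbonyl group. The carbocycle closes at the ester carbonyl in an exo-trig mode that is favoured in either reading, 6-(enolexo)-exo-trig if the C1=C8a enol ether attacks directly and 6-(enolendo)-exo-trig if the relayed dienolate does. No stereocentre is formed: C7 comes unchanged from 13, and because the chloride end reacts before the ester end its sense in the ring follows from reactivity alone. The step needs closure at C8a and not at C4, which should be secured by bromide adding at the unhindered C1–H and not at the substituted C3, by the peri clash that a side chain at C1 would suffer with the C8 carbonyl in the isomeric product while C–C bond formation stays reversible, and by free rotation about the push-pull C4a=C5 bond, which feeds the productive rotamer.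

Step 11
Reactants: 16 (R)-3-[(E)-3-(tert-butyldimethylsilyloxy)prop-1-enyl]-7-(methoxymethoxy)-7-methyl-6H-isochromene-6,8(7H)-dione
Product: 17 (R)-7-hydroxy-3-[(E)-3-hydroxyprop-1-enyl]-7-methyl-6H-isochromene-6,8(7H)-dione
Conditions: TFA/H2O (9:1), CH2Cl2, 0 °C → rt; aq NaHCO3 work-up
Reagents that add atoms: none
Why: Acid hydrolysis of the formaldehyde acetal (through its oxocarbenium ion) and of the primary silyl ether in one operation; the isochromenedione core tolerates protic acid and the quaternary C7 cannot epimerise.

Step 12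
Reactants: 17 (R)-7-hydroxy-3-[(E)-3-hydroxyprop-1-enyl]-7-methyl-6H-isochromene-6,8(7H)-dione
Product: 18 (R)-7-hydroxy-7-methyl-3-[(E)-3-oxoprop-1-enyl]-6H-isochromene-6,8(7H)-dione
Conditions: MnO2, CH2Cl2, rt
Reagents that add atoms: none
Why: Chemoselective MnO2 oxidation of the allylic primary alcohol to the (E)-enal; the tertiary C7 hydroxyl has no carbinol hydrogen and is untouched.

Step 13
Reactants: 19 orsellinic acid (2,4-dihydroxy-6-methylbenzoic acid)
Product: 20 tert-butyldimethylsilyl 2,4-bis(tert-butyldimethylsilyloxy)-6-methylbenzoate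
Conditions: TBSCl (3.3 equiv), imidazole, DMF, rt
Reagents that add atoms: tert-butyldimethylsilyl chloride, CC(C)(C)[Si](C)(C)Cl
Why: Exhaustive silylation of both phenols and the acid under imidazole catalysis at room temperature, which avoids the thermal decarboxylation of the free acid.

Step 14
Reactants: 20 tert-butyldimethylsilyl 2,4-bis(tert-butyldimethylsilyloxy)-6-methylbenzoate
Product: 21 2,4-bis(tert-butyldimethylsilyloxy)-6-methylbenzoyl chloride
Conditions: (COCl)2, DMF (cat.), CH2Cl2, 0 °C → rt
Reagents that add atoms: oxalyl chloride, O=C(Cl)C(Cl)=O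
Why: Direct conversion of a silyl ester into the acid chloride by the chloroiminium reagent formed from oxalyl chloride and DMF, under neutral conditions that leave the aryl silyl ethers intact.

Step 15
Reactants: 18 (R)-7-hydroxy-7-methyl-3-[(E)-3-oxoprop-1-enyl]-6H-isochromene-6,8(7H)-dione; 21 2,4-bis(tert-butyldimethylsilyloxy)-6-methylbenzoyl chloride
Product: 22 (R)-7-methyl-6,8-dioxo-3-[(E)-3-oxoprop-1-enyl]-7,8-dihydro-6H-isochromen-7-yl 2,4-bis(tert-butyldimethylsilyloxy)-6-methylbenzoate
Conditions: Et3N, DMAP, CH2Cl2, 0 °C → rt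
Reagents that add atoms: none
Why: DMAP-catalysed acylation through the N-acylpyridinium ion of the only hydroxyl left, which is made acidic by its two carbonyl neighbours; the C7–O bond is not broken, so configuration is retained.

Step 16
Reactants: 22 (R)-7-methyl-6,8-dioxo-3-[(E)-3-oxoprop-1-enyl]-7,8-dihydro-6H-isochromen-7-yl 2,4-bis(tert-butyldimethylsilyloxy)-6-methylbenzoate
Product: 23 (R)-7-methyl-6,8-dioxo-3-[(E)-3-oxoprop-1-enyl]-7,8-dihydro-6H-isochromen-7-yl 2,4-dihydroxy-6-methylbenzoate (CNP0200982.1)
Conditions: HF·pyridine, pyridine, THF, 0 °C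
Reagents that add atoms: none
Why: Fluoride-driven Si–O cleavage of the two aryl silyl ethers under mildly acidic conditions, which should leave the hindered benzoate, the enal and the base-sensitive pyran ring untouched.

Compound list
1 | maltol (3-hydroxy-2-methyl-4H-pyran-4-one) | CC1=C(O)C(=O)C=CO1 | starting material
2 | 2-methyl-4-oxo-4H-pyran-3-yl trifluoromethanesulfonate | CC1=C(OS(=O)(=O)C(F)(F)F)C(=O)C=CO1 | intermediate
3 | 2-methyl-4H-pyran-4-one | CC1=CC(=O)C=CO1 | intermediate
4 | (tert-butyldimethylsilyloxy)acetaldehyde | O=CCO[Si](C)(C)C(C)(C)C | starting material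
5 | (±)-2-[3-(tert-butyldimethylsilyloxy)-2-hydroxypropyl]-4H-pyran-4-one (racemic) | O=C1C=COC(CC(O)CO[Si](C)(C)C(C)(C)C)=C1 | intermediate
6 | 2-[(E)-3-(tert-butyldimethylsilyloxy)prop-1-enyl]-4H-pyran-4-one | O=C1C=COC(/C=C/CO[Si](C)(C)C(C)(C)C)=C1 | intermediate
7 | (±)-2-[(E)-3-(tert-butyldimethylsilyloxy)prop-1-enyl]-4-methyl-4H-pyran-4-ol (racemic, not isolated) | CC1(O)C=COC(/C=C/CO[Si](C)(C)C(C)(C)C)=C1 | intermediate
8 | 2-[(E)-3-(tert-butyldimethylsilyloxy)prop-1-enyl]-4-methylpyrylium tetrafluoroborate | Cc1cc(/C=C/CO[Si](C)(C)C(C)(C)C)[o+]cc1.F[B-](F)(F)F | intermediate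
9 | dimethyl methylmalonate | COC(=O)C(C)C(=O)OC | starting material
10 | dimethyl 2-hydroxy-2-methylmalonate | COC(=O)C(C)(O)C(=O)OC | intermediate
11 | dimethyl 2-(methoxymethoxy)-2-methylmalonate | COCOC(C)(C(=O)OC)C(=O)OC | intermediate
12 | (R)-3-methoxy-2-(methoxymethoxy)-2-methyl-3-oxopropanoic acid | COCO[C@](C(=O)OC)(C)C(=O)O | intermediate
13 | methyl (S)-3-chloro-2-(methoxymethoxy)-2-methyl-3-oxopropanoate | COCO[C@](C(=O)OC)(C)C(Cl)=O | intermediate
14 | 2-[(E)-3-(tert-butyldimethylsilyloxy)prop-1-enyl]-4-methylene-4H-pyran (not isolated) | C=C1C=COC(/C=C/CO[Si](C)(C)C(C)(C)C)=C1 | intermediate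
15 | methyl (R)-4-{2-[(E)-3-(tert-butyldimethylsilyloxy)prop-1-enyl]-4H-pyran-4-ylidene}-2-(methoxymethoxy)-2-methyl-3-oxobutanoate (ylidene isomers interconvert, not isolated) | COCO[C@](C(=O)OC)(C)C(=O)C=C1C=COC(/C=C/CO[Si](C)(C)C(C)(C)C)=C1 | intermediate
16 | (R)-3-[(E)-3-(tert-butyldimethylsilyloxy)prop-1-enyl]-7-(methoxymethoxy)-7-methyl-6H-isochromene-6,8(7H)-dione | COCO[C@]1(C)C(=O)C=C2C=C(/C=C/CO[Si](C)(C)C(C)(C)C)OC=C2C1=O | intermediate
17 | (R)-7-hydroxy-3-[(E)-3-hydroxyprop-1-enyl]-7-methyl-6H-isochromene-6,8(7H)-dione | O[C@]1(C)C(=O)C=C2C=C(/C=C/CO)OC=C2C1=O | intermediate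
18 | (R)-7-hydroxy-7-methyl-3-[(E)-3-oxoprop-1-enyl]-6H-isochromene-6,8(7H)-dione | O[C@]1(C)C(=O)C=C2C=C(/C=C/C=O)OC=C2C1=O | intermediate
19 | orsellinic acid (2,4-dihydroxy-6-methylbenzoic acid) | Cc1cc(O)cc(O)c1C(=O)O | starting material
20 | tert-butyldimethylsilyl 2,4-bis(tert-butyldimethylsilyloxy)-6-methylbenzoate | Cc1cc(O[Si](C)(C)C(C)(C)C)cc(O[Si](C)(C)C(C)(C)C)c1C(=O)O[Si](C)(C)C(C)(C)C | intermediate
21 | 2,4-bis(tert-butyldimethylsilyloxy)-6-methylbenzoyl chloride | Cc1cc(O[Si](C)(C)C(C)(C)C)cc(O[Si](C)(C)C(C)(C)C)c1C(Cl)=O | intermediate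
22 | (R)-7-methyl-6,8-dioxo-3-[(E)-3-oxoprop-1-enyl]-7,8-dihydro-6H-isochromen-7-yl 2,4-bis(tert-butyldimethylsilyloxy)-6-methylbenzoate | Cc1cc(O[Si](C)(C)C(C)(C)C)cc(O[Si](C)(C)C(C)(C)C)c1C(=O)O[C@]1(C)C(=O)C=C2C=C(/C=C/C=O)OC=C2C1=O | intermediate
23 | (R)-7-methyl-6,8-dioxo-3-[(E)-3-oxoprop-1-enyl]-7,8-dihydro-6H-isochromen-7-yl 2,4-dihydroxy-6-methylbenzoate (CNP0200982.1) | Cc1cc(O)cc(O)c1C(=O)O[C@]1(C)C(=O)C=C2C=C(/C=C/C=O)OC=C2C1=O | target

Total step count: 16. Longest linear sequence: 10 steps (steps 1 to 5, 10, 11, 12, 15 and 16); steps 6 to 9 and steps 13 and 14 are side branches.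

Steps most likely to fail

Step 10. The ring carbon may prove too weak a nucleophile for the methyl ester, so that the sequence stops at the ylidene ketone; closure may also take place at C4, or the acetal may be lost to the Lewis acid. The fallback uses known chemistry, sets out from 15 and returns at 16. Only the first acylation, a known reaction type, is run and 15 is isolated. Its methyl ester is hydrolysed with Me3SnOH (1,2-dichloroethane, 60 °C) to (R)-4-{2-[(E)-3-(tert-butyldimethylsilyloxy)prop-1-enyl]-4H-pyran-4-ylidene}-2-(methoxymethoxy)-2-methyl-3-oxobutanoic acid F1, kept cold to avoid decarboxylation. The acid is converted with 1-chloro-N,N,2-trimethylprop-1-en-1-amine into (R)-4-{2-[(E)-3-(tert-butyldimethylsilyloxy)prop-1-enyl]-4H-pyran-4-ylidene}-2-(methoxymethoxy)-2-methyl-3-oxobutanoyl chloride F2. This far stronger acyl donor should close onto C8a by Friedel–Crafts-type C-acylation of the enol ether carbon (i-Pr2NEt, CH2Cl2, 0 °C → rt), the reaction type by which vinyl ethers are acylated by reactive acid chlorides, to give 16.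

Step 8. The enzyme may discriminate poorly between the two enantiotopic ester groups, or may hydrolyse the other one and deliver the enantiomer of 12. The fallback sets out from 11 and returns at 12. Saponification with one equivalent of KOH in methanol gives (±)-3-methoxy-2-(methoxymethoxy)-2-methyl-3-oxopropanoic acid F3. The racemate is resolved by fractional crystallisation with the enantiomer of 1-phenylethylamine that places the (R)-acid in the less soluble salt. The salt 1-phenylethylammonium (R)-3-methoxy-2-(methoxymethoxy)-2-methyl-3-oxopropanoate F4 releases 12 on acidification.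

Step 5. The silyl ether may be cleaved, or the pyrylium ring, which is unsubstituted at C6, may be opened by the water set free during the acid ionisation; conjugate addition of MeLi is a further possibility. The fallback sets out from 6 and returns at 14, and avoids both acid and the pyrylium salt by a Peterson olefination. Me3SiCH2Li (THF, −78 °C) adds to the carbonyl group of 6 to give 2-[(E)-3-(tert-butyldimethylsilyloxy)prop-1-enyl]-4-[(trimethylsilyl)methyl]-4H-pyran-4-ol F5. KH in THF then induces syn-elimination of the silanolate and gives 14 directly as a solution, which enters step 10 at the acylation stage.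

Further compounds
F1 | step 10 | (R)-4-{2-[(E)-3-(tert-butyldimethylsilyloxy)prop-1-enyl]-4H-pyran-4-ylidene}-2-(methoxymethoxy)-2-methyl-3-oxobutanoic acid | COCO[C@](C(=O)O)(C)C(=O)C=C1C=COC(/C=C/CO[Si](C)(C)C(C)(C)C)=C1
F2 | step 10 | (R)-4-{2-[(E)-3-(tert-butyldimethylsilyloxy)prop-1-enyl]-4H-pyran-4-ylidene}-2-(methoxymethoxy)-2-methyl-3-oxobutanoyl chloride | COCO[C@](C(Cl)=O)(C)C(=O)C=C1C=COC(/C=C/CO[Si](C)(C)C(C)(C)C)=C1
F3 | step 8 | (±)-3-methoxy-2-(methoxymethoxy)-2-methyl-3-oxopropanoic acid | COCOC(C)(C(=O)OC)C(=O)O
F4 | step 8 | 1-phenylethylammonium (R)-3-methoxy-2-(methoxymethoxy)-2-methyl-3-oxopropanoate (one amine enantiomer, its stereocentre left unspecified in the SMILES) | CC([NH3+])c1ccccc1.COCO[C@](C(=O)OC)(C)C(=O)[O-]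
F5 | step 5 | 2-[(E)-3-(tert-butyldimethylsilyloxy)prop-1-enyl]-4-[(trimethylsilyl)methyl]-4H-pyran-4-ol | C[Si](C)(C)CC1(O)C=COC(/C=C/CO[Si](C)(C)C(C)(C)C)=C1
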